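## Retrosynthetic overview

1. The depside ester between C4–O of ring B and the carbonyl of ring A is cut last, giving ring B phenol 12 and ring A acid 14 (used as its chloride 15).
2. The strategy rests on ring B being a resorcinol with CO2H at C1, a free OH at C2, a separately addressable oxygen at C4, propyl at C6 and H at C3 and C5. Ring A has the same 2,4-dioxygenated 6-propylbenzoate skeleton, so 12 and 14 both derive from one monosilyl ether 11.
3. The benzene ring of 11 is cut to diazo ketone 6 and siloxyalkyne 7: the Wolff shift makes C5–C6, the [2+2] addition makes C2–C3 and C4–C5, and a 6-electron electrocyclisation closes C1–C2.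
4. Diazo ketone 6 comes from methyl ketone 4 by detrifluoroacetylative diazo transfer, and 4 from hexan-2-one and glyoxylic acid. An acid chloride/diazomethane route is avoided because diazomethane would add as a 1,3-dipole to the fumarate-like alkene.
5. Ring order: the benzene ring is made once, in step 4. One portion of 11 becomes ring B (step 5), another becomes ring A (steps 6 and 7), and the two are joined in step 8.

Key step: step 4

Assumption: (ethynyloxy)triisopropylsilane 7 is a known, distillable siloxyalkyne and is treated as a purchasable starting material.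

## Route

Step 1
Reactants: 1 hexan-2-one; 2 glyoxylic acid monohydrate
Product: 3 (E)-4-oxo-3-propylpent-2-enoic acid
Conditions: 85% H3PO4, 80 °C
Reagents that add atoms: none
Why: Acid-catalysed crossed aldol condensation: in phosphoric acid hexan-2-one should enolise toward its more substituted C3, which adds to the non-enolisable aldehyde of glyoxylic acid, and dehydration should leave the open-chain E keto acid (acetyl trans to CO2H), as in the known condensation of butanone with glyoxylic acid.

Step 2
Reactants: 3 (E)-4-oxo-3-propylpent-2-enoic acid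
Product: 4 benzyl (E)-4-oxo-3-propylpent-2-enoate
Conditions: BnBr, KHCO3, DMF, rt
Reagents that add atoms: benzyl bromide (BrCc1ccccc1)
Why: Carboxylate O-alkylation (SN2 on benzyl bromide) with a weak base forms the benzyl ester without touching the enone or its E geometry.

Step 3
Reactants: 4 benzyl (E)-4-oxo-3-propylpent-2-enoate
Product: 6 benzyl (E)-5-diazo-4-oxo-3-propylpent-2-enoate, via trifluoroacetyl diketone 5 (not isolated)
Conditions: LiN(SiMe3)2, THF, −78 °C; CF3CO2CH2CF3; aq. HCl work-up; then MsN3, Et3N, H2O, MeCN, rt
Reagents that add atoms: methanesulfonyl azide (CS(=O)(=O)N=[N+]=[N-]); 2,2,2-trifluoroethyl trifluoroacetate (O=C(OCC(F)(F)F)C(F)(F)F; its CF3CO group is carried only in intermediate 5)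
Why: Danheiser detrifluoroacetylative diazo transfer: the methyl group is the only enolisable position of the ketone, its lithium enolate undergoes Claisen-type C-acylation with the trifluoroacetate, and the activated diketone 5 takes up the diazo group from the sulfonyl azide (Regitz transfer) with loss of the trifluoroacetyl group, so no diazomethane is needed.

Step 4
Reactants: 6 benzyl (E)-5-diazo-4-oxo-3-propylpent-2-enoate; 7 (ethynyloxy)triisopropylsilane
Product: 11 benzyl 2-hydroxy-6-propyl-4-(triisopropylsilyloxy)benzoate, via vinylketene 8 (not isolated), via 4-vinylcyclobutenone 9 (not isolated), via dienylketene 10 (not isolated)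
Conditions: 7 (1.5 equiv), hν (Hg lamp, Pyrex filter, >300 nm), ClCH2CH2Cl, rt; then 80 °C
Reagents that add atoms: none
Why: Light expels N2 from 6 and the alkenyl group shifts to the former diazo carbon (Wolff rearrangement, new C5–C6 bond) to give vinylketene 8, whose ketene C=C adds the siloxyalkyne in a [2+2] cycloaddition (C2–C3 and C4–C5); the resulting 4-vinylcyclobutenone 9 then opens by 4-electron electrocyclic ring opening to dienylketene 10. Ring B closes on warming by 6-electron electrocyclisation of 10 between the ketene carbon and the ester-bearing alkene terminus (C1–C2), and tautomerisation of the cyclohexadienone gives the phenol. This is the Danheiser benzannulation in its photochemical Wolff variant, known for unsaturated diazo ketones and siloxyalkynes as a route to resorcinol monosilyl ethers; the substrate differs only in the ester on the alkene terminus, which should make the ketene more electrophilic toward the electron-rich alkyne. No stereocentre is formed. The regiochemistry needed (silyloxy para to the ester and meta to the new hydroxyl) follows from the polarisation of 7, whose nucleophilic unsubstituted carbon bonds to the ketene carbonyl carbon. The E geometry of 6, retained in the 1,2-shift, holds the ester carbonyl away from the ketene so that oxa-electrocyclisation to a pyranone cannot compete, and irradiation above 300 nm for the shortest time needed should limit E/Z photoisomerisation.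

Step 5
Reactants: 11 benzyl 2-hydroxy-6-propyl-4-(triisopropylsilyloxy)benzoate
Product: 12 benzyl 2,4-dihydroxy-6-propylbenzoate (benzyl divarate)
Conditions: Bu4NF, AcOH, THF, 0 °C
Reagents that add atoms: none
Why: Fluoride-induced cleavage of the aryl silyl ether (driven by Si–F bond formation), buffered with acetic acid so that the benzyl ester stays intact.

Step 6
Reactants: 11 benzyl 2-hydroxy-6-propyl-4-(triisopropylsilyloxy)benzoate
Product: 13 benzyl 2-methoxy-6-propyl-4-(triisopropylsilyloxy)benzoate
Conditions: MeI, K2CO3, acetone, reflux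
Reagents that add atoms: iodomethane (CI)
Why: Williamson O-methylation of the only free phenol; the chelated C2–OH needs the carbonate/acetone reflux conditions usual for salicylates, which the aryl TIPS ether and the benzyl ester should tolerate in the absence of protic nucleophiles.

Step 7
Reactants: 13 benzyl 2-methoxy-6-propyl-4-(triisopropylsilyloxy)benzoate
Product: 14 2-methoxy-6-propyl-4-(triisopropylsilyloxy)benzoic acid
Conditions: H2 (1 atm), Pd/C (10%), EtOAc, rt
Reagents that add atoms: none
Why: Catalytic hydrogenolysis cleaves the benzylic C–O bond, away from the hindered carbonyl, and leaves the aryl silyl and methyl ethers intact.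

Step 8
Reactants: 14 2-methoxy-6-propyl-4-(triisopropylsilyloxy)benzoic acid; 12 benzyl 2,4-dihydroxy-6-propylbenzoate
Product: 16 benzyl 2-hydroxy-4-{[2-methoxy-6-propyl-4-(triisopropylsilyloxy)benzoyl]oxy}-6-propylbenzoate, via acid chloride 15 (not isolated)
Conditions: (COCl)2, DMF (cat.), CH2Cl2, 0 °C to rt; evaporate; then 12, Et3N, DMAP (cat.), CH2Cl2, 0 °C to rt
Reagents that add atoms: oxalyl chloride (ClC(=O)C(Cl)=O; its chlorine is carried only in intermediate 15)
Why: Acid chloride formation followed by base-mediated O-acylation (classical depside coupling): the C4–OH of 12 is the more acidic, unchelated phenol, while the C2–OH is held in a hydrogen bond to the ester carbonyl, so the ester should form at C4–O.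

Step 9
Reactants: 16 benzyl 2-hydroxy-4-{[2-methoxy-6-propyl-4-(triisopropylsilyloxy)benzoyl]oxy}-6-propylbenzoate
Product: 17 benzyl 2-hydroxy-4-[(4-hydroxy-2-methoxy-6-propylbenzoyl)oxy]-6-propylbenzoate
Conditions: Bu4NF, AcOH, THF, 0 °C
Reagents that add atoms: none
Why: Buffered fluoride desilylation of the aryl TIPS ether; acetic acid protonates the liberated phenoxide so that the hindered depside ester and the benzyl ester are not attacked.

Step 10
Reactants: 17 benzyl 2-hydroxy-4-[(4-hydroxy-2-methoxy-6-propylbenzoyl)oxy]-6-propylbenzoate
Product: 18 2-hydroxy-4-[(4-hydroxy-2-methoxy-6-propylbenzoyl)oxy]-6-propylbenzoic acid (CNP0147807.0)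
Conditions: H2 (1 atm), Pd/C (10%), EtOAc, rt
Reagents that add atoms: none
Why: Hydrogenolysis of the benzyl ester at room temperature should release the salicylic acid without touching the aryl ester and without the heat that could decarboxylate it.

## Compound list

1 | hexan-2-one | CCCCC(C)=O | starting material
2 | glyoxylic acid monohydrate (2,2-dihydroxyacetic acid) | OC(O)C(=O)O | starting material
3 | (E)-4-oxo-3-propylpent-2-enoic acid | CCC/C(C(C)=O)=C\C(=O)O | intermediate
4 | benzyl (E)-4-oxo-3-propylpent-2-enoate | CCC/C(C(C)=O)=C\C(=O)OCc1ccccc1 | intermediate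
5 | benzyl (E)-7,7,7-trifluoro-4,6-dioxo-3-propylhept-2-enoate (not isolated) | CCC/C(C(=O)CC(=O)C(F)(F)F)=C\C(=O)OCc1ccccc1 | intermediate
6 | benzyl (E)-5-diazo-4-oxo-3-propylpent-2-enoate | CCC/C(C(=O)C=[N+]=[N-])=C\C(=O)OCc1ccccc1 | intermediate
7 | (ethynyloxy)triisopropylsilane | C#CO[Si](C(C)C)(C(C)C)C(C)C | starting material
8 | benzyl (E)-5-oxo-3-propylpenta-2,4-dienoate (vinylketene, not isolated) | CCC/C(C=C=O)=C\C(=O)OCc1ccccc1 | intermediate
9 | benzyl (E)-3-[4-oxo-2-(triisopropylsilyloxy)cyclobut-2-en-1-yl]hex-2-enoate (racemic, not isolated) | CCC/C(C1C(=O)C=C1O[Si](C(C)C)(C(C)C)C(C)C)=C\C(=O)OCc1ccccc1 | intermediate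
10 | benzyl (2E,4E)-7-oxo-3-propyl-5-(triisopropylsilyloxy)hepta-2,4,6-trienoate (dienylketene, not isolated) | O=C=C/C(O[Si](C(C)C)(C(C)C)C(C)C)=C\C(CCC)=C\C(=O)OCc1ccccc1 | intermediate
11 | benzyl 2-hydroxy-6-propyl-4-(triisopropylsilyloxy)benzoate | CCCc1cc(O[Si](C(C)C)(C(C)C)C(C)C)cc(O)c1C(=O)OCc1ccccc1 | intermediate
12 | benzyl 2,4-dihydroxy-6-propylbenzoate (benzyl divarate) | CCCc1cc(O)cc(O)c1C(=O)OCc1ccccc1 | intermediate
13 | benzyl 2-methoxy-6-propyl-4-(triisopropylsilyloxy)benzoate | CCCc1cc(O[Si](C(C)C)(C(C)C)C(C)C)cc(OC)c1C(=O)OCc1ccccc1 | intermediate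
14 | 2-methoxy-6-propyl-4-(triisopropylsilyloxy)benzoic acid | CCCc1cc(O[Si](C(C)C)(C(C)C)C(C)C)cc(OC)c1C(=O)O | intermediate
15 | 2-methoxy-6-propyl-4-(triisopropylsilyloxy)benzoyl chloride (not isolated) | CCCc1cc(O[Si](C(C)C)(C(C)C)C(C)C)cc(OC)c1C(Cl)=O | intermediate
16 | benzyl 2-hydroxy-4-{[2-methoxy-6-propyl-4-(triisopropylsilyloxy)benzoyl]oxy}-6-propylbenzoate | CCCc1cc(OC(=O)c2c(CCC)cc(O[Si](C(C)C)(C(C)C)C(C)C)cc2OC)cc(O)c1C(=O)OCc1ccccc1 | intermediate
17 | benzyl 2-hydroxy-4-[(4-hydroxy-2-methoxy-6-propylbenzoyl)oxy]-6-propylbenzoate | CCCc1cc(OC(=O)c2c(CCC)cc(O)cc2OC)cc(O)c1C(=O)OCc1ccccc1 | intermediate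
18 | 2-hydroxy-4-[(4-hydroxy-2-methoxy-6-propylbenzoyl)oxy]-6-propylbenzoic acid | CCCc1cc(OC(=O)c2c(CCC)cc(O)cc2OC)cc(O)c1C(=O)O | target

## Count and risks

Total step count: 10. Longest linear sequence: 9 steps (steps 1, 2, 3, 4, 6, 7, 8, 9 and 10; step 5 is the side branch to ring B).

**Step 4 (benzannulation).** The E-alkene may photoisomerise before or after the Wolff shift, which would bring the ester carbonyl next to the ketene and divert it into oxa-electrocyclisation to a pyranone. The electron-poor vinylketene may also dimerise faster than it adds the alkyne. In that case the ring is not built by annulation but taken from a preformed resorcinol. This fallback does not branch from an intermediate of the route: it sets out from purchased 5-propylbenzene-1,3-diol F1 and comes back at 12 and, one step later, at 11. Ortho-carboxylation of 5-propylbenzene-1,3-diol F1 with MeOMgOCO2Me in DMF at 120 °C (Kolbe–Schmitt type, as used for alkylresorcinols) should give 2,4-dihydroxy-6-propylbenzoic acid F2. Benzylation of the carboxylate (BnBr, KHCO3, DMF) gives 12. One equivalent of TIPSCl with imidazole in CH2Cl2 at 0 °C should silylate the unchelated C4–OH of 12 to give 11 for the ring A branch.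

**Step 3 (diazo transfer).** The lithium enolate of 4 may add in Michael fashion to the 4-oxo-enoate of unreacted 4, or the base may remove the propyl CH2 proton gamma to the ester, so that trifluoroacetylation becomes unselective. The diazo group is then introduced without a strong base, setting out from 4 and coming back at 6. Soft enolisation with Me3SiOTf/Et3N (CH2Cl2, 0 °C) should give the silyl dienol ether benzyl (E)-3-propyl-4-(trimethylsilyloxy)penta-2,4-dienoate F3. N-Bromosuccinimide in THF at −78 °C converts it into the bromomethyl ketone benzyl (E)-5-bromo-4-oxo-3-propylpent-2-enoate F4. Treatment with N,N'-ditosylhydrazine and DBU in THF at 0 °C (Fukuyama diazo synthesis) should then give 6.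

**Step 1 (aldol condensation).** Condensation may take place at the methyl group of 1 instead of C3, or the product may isomerise to the Z acid, which closes to a hydroxybutenolide pseudo-acid. The C3 regiochemistry is then fixed beforehand with a silyl enol ether, setting out from 1 and coming back at 4 (bypassing 3 and step 2). TMSCl, NaI and Et3N in MeCN should give the more substituted enol ether (Z)-trimethyl(hex-2-en-2-yloxy)silane F5. Mukaiyama aldol addition to benzyl glyoxylate (O=CC(=O)OCc1ccccc1) with TiCl4 in CH2Cl2 at −78 °C gives benzyl 3-acetyl-2-hydroxyhexanoate F6. MsCl/Et3N converts it into benzyl 3-acetyl-2-(methylsulfonyloxy)hexanoate F7, and DBU effects E1cB elimination to 4, with the E isomer expected to predominate and any Z isomer removed by chromatography.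

## Further compounds

F1 | step 4 | 5-propylbenzene-1,3-diol (purchased) | CCCc1cc(O)cc(O)c1
F2 | step 4 | 2,4-dihydroxy-6-propylbenzoic acid | CCCc1cc(O)cc(O)c1C(=O)O
F3 | step 3 | benzyl (E)-3-propyl-4-(trimethylsilyloxy)penta-2,4-dienoate | CCC/C(C(=C)O[Si](C)(C)C)=C\C(=O)OCc1ccccc1
F4 | step 3 | benzyl (E)-5-bromo-4-oxo-3-propylpent-2-enoate | CCC/C(C(=O)CBr)=C\C(=O)OCc1ccccc1
F5 | step 1 | (Z)-trimethyl(hex-2-en-2-yloxy)silane | C/C(O[Si](C)(C)C)=C/CCC
F6 | step 1 | benzyl 3-acetyl-2-hydroxyhexanoate (diastereomer mixture) | CCCC(C(C)=O)C(O)C(=O)OCc1ccccc1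
F7 | step 1 | benzyl 3-acetyl-2-(methylsulfonyloxy)hexanoate (diastereomer mixture) | CCCC(C(C)=O)C(OS(C)(=O)=O)C(=O)OCc1ccccc1
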